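**Retrosynthetic overview**

- The strategy rests on two allylic C–O carbons. Chromene C2 is a fully substituted ether carbon bonded to O1, CH3, the C3=C4 ring alkene and side-chain C1'. Lactone C5 is a C–O carbon next to the endocyclic C3=C4 alkene of the furanone. Both heterocycles are therefore masked vinyl carbinol derivatives.
- Both rings are opened at their cis alkenes (pyran C3=C4, butenolide C3=C4) by ring-closing metathesis, giving an acyclic hexaene that is an aryl ether and a 2-alkylacrylate ester.
- The ester is cut to a 2-alkylacrylic acid and a secondary vinyl carbinol. The O1–C2 bond is cut to a doubly ortho-substituted 2-vinylphenol and a primary allylic carbonate (asymmetric Pd π-allyl O-alkylation at the tertiary terminus).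
- The C13 chain comes from a B-alkyl Suzuki coupling (C2'–C3' bond) of a dienol with a vinyl iodide made from (S)-2-vinyloxirane, whose C–O bond becomes lactone C5.
- Ring order: the benzene ring is bought; the pyran ring and the butenolide close together in one double metathesis, after all other skeletal bonds are in place.

Key step: step 9

The enantiomer of the DACH bis(2-diphenylphosphinobenzamide) ligand in step 9 is the one that delivers the S ether from the E carbonate. The sense is to be checked on the first batch.

**Step 1**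
Reactants: 1 2-methylhydroquinone
Product: 2 2-methyl-4-(triisopropylsilyloxy)phenol
Conditions: TIPSCl (1.0 equiv), imidazole, DMF, 0 °C; 1 in slight excess
Reagents that add atoms: triisopropylsilyl chloride, CC(C)[Si](Cl)(C(C)C)C(C)C
Why: Phenol silylation; the 4-OH, flanked by two hydrogens, should react with the bulky silyl chloride faster than the 1-OH next to the methyl group, and the slight excess of 1 limits bis-silylation (regioisomer and bis-ether removed by chromatography).

**Step 2**
Reactants: 2 2-methyl-4-(triisopropylsilyloxy)phenol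
Product: 3 2-hydroxy-3-methyl-5-(triisopropylsilyloxy)benzaldehyde
Conditions: MgCl2, Et3N, (CH2O)n, MeCN, reflux; 1 M HCl work-up
Reagents that add atoms: paraformaldehyde (formaldehyde), C=O
Why: Magnesium-mediated ortho-formylation (Casnati–Skattebøl): the magnesium phenoxide delivers formaldehyde to the only free ortho position and a second formaldehyde oxidises the benzylic alkoxide to the aldehyde, while the aryl silyl ether is inert to MgCl2/Et3N.

**Step 3**
Reactants: 3 2-hydroxy-3-methyl-5-(triisopropylsilyloxy)benzaldehyde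
Product: 4 2-methyl-4-(triisopropylsilyloxy)-6-vinylphenol
Conditions: Ph3PCH3Br (2.5 equiv), NaHMDS (2.4 equiv), THF, 0 °C to rt; aq. NH4Cl; stored cold with BHT
Reagents that add atoms: methyltriphenylphosphonium bromide, C[P+](c1ccccc1)(c1ccccc1)c1ccccc1.[Br-]
Why: Wittig methylenation; the first equivalent of base only forms the phenoxide, which does not stop methylenation of the salicylaldehyde, and the non-nucleophilic amide base leaves the aryl silyl ether intact.

**Step 4**
Reactants: 5 (E)-3-methylpent-2-en-4-yn-1-ol
Product: 6 (E)-3-methylpenta-2,4-dien-1-ol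
Conditions: Zn(Cu/Ag), MeOH/H2O, 45 °C
Reagents that add atoms: none
Why: Activated-zinc (Boland-type) semireduction of a conjugated alkyne; the enyne is taken to the diene without over-reduction and the trisubstituted E alkene is untouched.

**Step 5**
Reactants: 7 (S)-2-vinyloxirane
Product: 8 (R)-hex-1-en-5-yn-3-ol
Conditions: HC≡CLi·H2NCH2CH2NH2, DMSO, 0 °C to rt; H2O
Reagents that add atoms: lithium acetylide ethylenediamine complex, [Li]C#C.NCCN
Why: SN2 opening of a monosubstituted epoxide by a hard acetylide at the unhindered CH2 terminus (no Lewis acid, so the allylic C–O bond is not activated); the stereocentre is not involved and is carried over from 7, the descriptor becoming R only through the change of priorities.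

**Step 6**
Reactants: 8 (R)-hex-1-en-5-yn-3-ol
Product: 10 (R,E)-6-iodo-5-methylhexa-1,5-dien-3-ol, via dimethylaluminium (R,E)-6-(dimethylalumanyl)-5-methylhexa-1,5-dien-3-olate 9 (not isolated)
Conditions: AlMe3 (3 equiv), Cp2ZrCl2 (0.3 equiv), CH2Cl2, 0 °C to rt; then I2, THF, −30 to 0 °C; aq. Rochelle salt/NaHCO3/Na2S2O3
Reagents that add atoms: trimethylaluminium, C[Al](C)C; iodine, II
Why: Negishi Zr-catalysed carboalumination: after the hydroxyl is converted into its aluminium alkoxide, Me–Al adds syn across the terminal alkyne (methyl to the internal carbon) much faster than to the monosubstituted alkene, and iodinolysis of the C–Al bond with retention gives the E iodide.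

**Step 7**
Reactants: 6 (E)-3-methylpenta-2,4-dien-1-ol; 10 (R,E)-6-iodo-5-methylhexa-1,5-dien-3-ol
Product: 12 (2E,6E,9R)-3,7-dimethylundeca-2,6,10-triene-1,9-diol, via 9-[(E)-3-methyl-5-(9-borabicyclo[3.3.1]nonan-9-yloxy)pent-3-en-1-yl]-9-borabicyclo[3.3.1]nonane 11 (not isolated)
Conditions: 6 (1.3 equiv), 9-BBN (2.6 equiv), THF, 0 °C to rt; aq. Cs2CO3; then 10, Pd(dppf)Cl2·CH2Cl2 (5 mol%), AsPh3, DMF, rt, dark
Reagents that add atoms: none
Why: B-alkyl Suzuki–Miyaura coupling: 9-BBN first masks the hydroxyl as its borinate and then adds to the terminal CH2 of the less hindered vinyl group of the diene, and the primary alkylborane couples with the alkenyl iodide with retention of the E geometry; residual B–H is destroyed by the aqueous base before 10 is added, so that its vinyl group is not hydroborated.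

**Step 8**
Reactants: 12 (2E,6E,9R)-3,7-dimethylundeca-2,6,10-triene-1,9-diol
Product: 13 (2E,6E,9R)-9-hydroxy-3,7-dimethylundeca-2,6,10-trien-1-yl methyl carbonate
Conditions: ClCO2Me (1.05 equiv), pyridine, CH2Cl2, −40 to −20 °C
Reagents that add atoms: methyl chloroformate, COC(=O)Cl
Why: Chemoselective acylation; the primary allylic alcohol reacts with one equivalent of chloroformate at low temperature much faster than the more hindered secondary allylic alcohol.

**Step 9**
Reactants: 4 2-methyl-4-(triisopropylsilyloxy)-6-vinylphenol; 13 (2E,6E,9R)-9-hydroxy-3,7-dimethylundeca-2,6,10-trien-1-yl methyl carbonate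
Product: 14 (3R,5E,9S)-5,9-dimethyl-9-[2-methyl-4-(triisopropylsilyloxy)-6-vinylphenoxy]undeca-1,5,10-trien-3-ol
Conditions: Pd2(dba)3·CHCl3 (2.5 mol%), N,N'-(trans-cyclohexane-1,2-diyl)bis[2-(diphenylphosphino)benzamide] (7.5 mol%, whichever enantiomer leads to the 9S ether), 4 (1.1 equiv), CH2Cl2 (0.2 M), 0 °C to rt, dark; stopped at full conversion of 13
Reagents that add atoms: none
Why: Asymmetric Tsuji–Trost allylic O-alkylation: Pd(0)–ligand ionises the primary carbonate of 13 with loss of CO2, the methoxide set free deprotonates phenol 4, the diastereomeric π-allyl complexes interconvert by π-σ-π at the unsubstituted CH2 terminus, and the phenoxide attacks the more substituted, more cationic terminus from the face opposite palladium inside the chiral pocket. The closest known reaction type is the Pd-catalysed asymmetric O-allylation of phenols by trisubstituted allylic carbonates with DACH bisphosphine ligands (established for 2-methyl-2-vinylchromans), together with Pd-catalysed O-allylation of hindered phenols to 1,1-dialkylallyl aryl ethers. No ring closes in this step: it forms only the O1–C2 bond, placing the C2 vinyl group next to the styrene for the later six-membered pyran closure and leaving the C5 vinyl carbinol for the later five-membered lactone closure. The new quaternary centre (S) is set by the ligand alone, the remote C5 carbinol having no influence. The step needs attack at the tertiary and not the CH2 terminus, and on one allyl face; these are secured by the ligand pocket acting on the defined E geometry of 13, by the carbonate being the only ionisable group (the C5 oxygen is a free alcohol and no lactone exists yet), by the electron-rich aryloxide being a poor leaving group so that the kinetic branched ether is not re-ionised to the linear isomer, and by the blocked ortho and para positions of 4, which exclude Claisen and C-allylation pathways.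

**Step 10**
Reactants: 15 5-bromo-2-methylpent-2-ene; 16 triethyl phosphonoacetate
Product: 17 ethyl 2-(diethoxyphosphoryl)-6-methylhept-5-enoate
Conditions: NaH, 16 (1.3 equiv), DMSO, rt; then 15, 60 °C
Reagents that add atoms: none
Why: SN2 C-alkylation of the sodium salt of the phosphonoacetate by a primary bromide; the excess of phosphonate suppresses dialkylation.

**Step 11**
Reactants: 17 ethyl 2-(diethoxyphosphoryl)-6-methylhept-5-enoate
Product: 18 ethyl 6-methyl-2-methylenehept-5-enoate
Conditions: 37% aq. HCHO, K2CO3, H2O/THF, rt to 70 °C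
Reagents that add atoms: formaldehyde, C=O
Why: Horner–Wadsworth–Emmons methylenation with aqueous formaldehyde gives the 2-alkylacrylate; the mild carbonate base does not isomerise the product.

**Step 12**
Reactants: 18 ethyl 6-methyl-2-methylenehept-5-enoate
Product: 19 6-methyl-2-methylenehept-5-enoic acid
Conditions: LiOH·H2O, THF/MeOH/H2O, rt; then 1 M HCl to pH 3
Reagents that add atoms: lithium hydroxide, [Li+].[OH-]
Why: Ester saponification; the 2-substituted acrylate resists conjugate addition of hydroxide at room temperature.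

**Step 13**
Reactants: 14 (3R,5E,9S)-5,9-dimethyl-9-[2-methyl-4-(triisopropylsilyloxy)-6-vinylphenoxy]undeca-1,5,10-trien-3-ol; 19 6-methyl-2-methylenehept-5-enoic acid
Product: 20 (3R,5E,9S)-5,9-dimethyl-9-[2-methyl-4-(triisopropylsilyloxy)-6-vinylphenoxy]undeca-1,5,10-trien-3-yl 6-methyl-2-methylenehept-5-enoate
Conditions: DCC (1.3 equiv), DMAP (0.3 equiv), CH2Cl2, 0 °C to rt
Reagents that add atoms: none
Why: Steglich esterification through the O-acylisourea and acylpyridinium; the secondary allylic alcohol is the only free hydroxyl, and the neutral conditions spare the acid-labile tertiary allyl aryl ether and the aryl silyl ether.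

**Step 14**
Reactants: 20 (3R,5E,9S)-5,9-dimethyl-9-[2-methyl-4-(triisopropylsilyloxy)-6-vinylphenoxy]undeca-1,5,10-trien-3-yl 6-methyl-2-methylenehept-5-enoate
Product: 21 O-triisopropylsilyl tuberatolide B, (R)-5-{(E)-5-[(S)-2,8-dimethyl-6-(triisopropylsilyloxy)-2H-chromen-2-yl]-2-methylpent-2-en-1-yl}-3-(4-methylpent-3-en-1-yl)furan-2(5H)-one
Conditions: Grubbs II (2 × 5 mol%), 1,4-benzoquinone (10 mol%), degassed CH2Cl2 (2 mM), 40 °C, Ar, dark; ethyl vinyl ether quench
Reagents that add atoms: none
Why: Double ring-closing metathesis: the catalyst loads on the two monosubstituted alkenes (styrene and C5 vinyl), then closes the six-membered pyran onto the C2 vinyl group and the five-membered butenolide onto the 1,1-disubstituted acrylate, each with loss of ethylene; the trisubstituted chain alkenes could only give four- or eight-membered rings and should not compete, and neither stereocentre is touched.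

**Step 15**
Reactants: 21 O-triisopropylsilyl tuberatolide B
Product: 22 tuberatolide B, (R)-5-{(E)-5-[(S)-6-hydroxy-2,8-dimethyl-2H-chromen-2-yl]-2-methylpent-2-en-1-yl}-3-(4-methylpent-3-en-1-yl)furan-2(5H)-one
Conditions: TBAF (1.2 equiv), AcOH (1.5 equiv), THF, 0 °C, Ar, dark
Reagents that add atoms: none
Why: Fluoride cleavage of the aryl silyl ether; acetic acid buffering keeps the medium from deprotonating the γ-position (C5) of the butenolide, so the lactone stereocentre should not epimerise, and exclusion of light and strong acid avoids electrocyclic opening of the chromene that would scramble C2.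

**Compound list**

1 | 2-methylhydroquinone | Cc1cc(O)ccc1O | starting material
2 | 2-methyl-4-(triisopropylsilyloxy)phenol | Cc1cc(O[Si](C(C)C)(C(C)C)C(C)C)ccc1O | intermediate
3 | 2-hydroxy-3-methyl-5-(triisopropylsilyloxy)benzaldehyde | O=Cc1cc(O[Si](C(C)C)(C(C)C)C(C)C)cc(C)c1O | intermediate
4 | 2-methyl-4-(triisopropylsilyloxy)-6-vinylphenol | C=Cc1cc(O[Si](C(C)C)(C(C)C)C(C)C)cc(C)c1O | intermediate
5 | (E)-3-methylpent-2-en-4-yn-1-ol | C#C/C(C)=C/CO | starting material
6 | (E)-3-methylpenta-2,4-dien-1-ol | C=C/C(C)=C/CO | intermediate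
7 | (S)-2-vinyloxirane | C=C[C@H]1CO1 | starting material
8 | (R)-hex-1-en-5-yn-3-ol | C=C[C@@H](CC#C)O | intermediate
9 | dimethylaluminium (R,E)-6-(dimethylalumanyl)-5-methylhexa-1,5-dien-3-olate | C=C[C@@H](C/C(C)=C/[Al](C)C)O[Al](C)C | intermediate (not isolated)
10 | (R,E)-6-iodo-5-methylhexa-1,5-dien-3-ol | C=C[C@@H](C/C(C)=C/I)O | intermediate
11 | 9-[(E)-3-methyl-5-(9-borabicyclo[3.3.1]nonan-9-yloxy)pent-3-en-1-yl]-9-borabicyclo[3.3.1]nonane | C/C(CCB1C2CCCC1CCC2)=C\COB1C2CCCC1CCC2 | intermediate (not isolated)
12 | (2E,6E,9R)-3,7-dimethylundeca-2,6,10-triene-1,9-diol | C=C[C@@H](C/C(C)=C/CC/C(C)=C/CO)O | intermediate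
13 | (2E,6E,9R)-9-hydroxy-3,7-dimethylundeca-2,6,10-trien-1-yl methyl carbonate | C=C[C@@H](C/C(C)=C/CC/C(C)=C/COC(=O)OC)O | intermediate
14 | (3R,5E,9S)-5,9-dimethyl-9-[2-methyl-4-(triisopropylsilyloxy)-6-vinylphenoxy]undeca-1,5,10-trien-3-ol | C=C[C@@H](C/C(C)=C/CC[C@@](C)(C=C)Oc1c(C)cc(O[Si](C(C)C)(C(C)C)C(C)C)cc1C=C)O | intermediate
15 | 5-bromo-2-methylpent-2-ene | CC(C)=CCCBr | starting material
16 | triethyl phosphonoacetate | CCOC(=O)CP(=O)(OCC)OCC | starting material
17 | ethyl 2-(diethoxyphosphoryl)-6-methylhept-5-enoate | CCOC(=O)C(CCC=C(C)C)P(=O)(OCC)OCC | intermediate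
18 | ethyl 6-methyl-2-methylenehept-5-enoate | CCOC(=O)C(=C)CCC=C(C)C | intermediate
19 | 6-methyl-2-methylenehept-5-enoic acid | CC(C)=CCCC(=C)C(=O)O | intermediate
20 | (3R,5E,9S)-5,9-dimethyl-9-[2-methyl-4-(triisopropylsilyloxy)-6-vinylphenoxy]undeca-1,5,10-trien-3-yl 6-methyl-2-methylenehept-5-enoate | C=C[C@@H](C/C(C)=C/CC[C@@](C)(C=C)Oc1c(C)cc(O[Si](C(C)C)(C(C)C)C(C)C)cc1C=C)OC(=O)C(=C)CCC=C(C)C | intermediate
21 | O-triisopropylsilyl tuberatolide B | CC(C)=CCCC1=C[C@@H](C/C(C)=C/CC[C@@]2(C)C=Cc3cc(O[Si](C(C)C)(C(C)C)C(C)C)cc(C)c3O2)OC1=O | intermediate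
22 | tuberatolide B | CC(C)=CCCC1=C[C@@H](C/C(C)=C/CC[C@@]2(C)C=Cc3cc(O)cc(C)c3O2)OC1=O | target

**Step count and risks**

Total step count: 15.
Longest linear sequence: 8 steps, from (S)-2-vinyloxirane 7 (steps 5, 6, 7, 8, 9, 13, 14, 15).

Steps most likely to fail:

1. Step 9. The doubly ortho-substituted phenoxide may attack the CH2 terminus of the π-allyl unit instead of the tertiary one, or the intermolecular attack may show poor facial selectivity. The Z carbonate is only a tuning handle; the fallback makes the C–O union intramolecular, which is the established mode of this reaction, and joins the chain afterwards. It sets out from 4 and comes back to the route at 21. But-2-yn-1-ol (bought) is reduced with Red-Al and the alkenylaluminate iodinated to (Z)-3-iodobut-2-en-1-ol F1. The styrene of 4 is hydroborated with 9-BBN (two equivalents, the phenol consuming one) and the borane coupled with F1 under Suzuki conditions to (Z)-5-[2-hydroxy-3-methyl-5-(triisopropylsilyloxy)phenyl]-3-methylpent-2-en-1-ol F2. Its primary hydroxyl is converted with methyl chloroformate and pyridine at −20 °C into (Z)-5-[2-hydroxy-3-methyl-5-(triisopropylsilyloxy)phenyl]-3-methylpent-2-en-1-yl methyl carbonate F3, the hindered phenol staying free. Pd2(dba)3·CHCl3, the Trost ligand (the antipode that delivers the R product) and AcOH in CH2Cl2 close the pyran by 6-exo attack of the phenol on the tertiary allyl terminus, giving (R)-2,8-dimethyl-6-(triisopropylsilyloxy)-2-vinylchroman F4. DDQ in hot dioxane dehydrogenates C3–C4 to (S)-2,8-dimethyl-6-(triisopropylsilyloxy)-2-vinyl-2H-chromene F5. 9-BBN then adds to the monosubstituted vinyl group only, and Suzuki coupling of this borane with 10 gives (3R,5E)-8-[(S)-2,8-dimethyl-6-(triisopropylsilyloxy)-2H-chromen-2-yl]-5-methylocta-1,5-dien-3-ol F6. DCC/DMAP esterification with 19 gives its 6-methyl-2-methylenehept-5-enoate F7, and a single ring-closing metathesis (Grubbs II) of the acrylate with the C5 vinyl group gives 21.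

2. Step 14. Closure of the lactone onto the 1,1-disubstituted acrylate may lag, so that cross-metathesis or oligomerisation through the free C5 vinyl group, or ruthenium hydride alkene migration, takes over. The fallback moves the lactone closure to an unsubstituted acrylate and adds the side chain afterwards by cross-coupling. It sets out from 14 and comes back at 21. Alcohol 14 is acylated with acryloyl chloride and i-Pr2NEt to (3R,5E,9S)-5,9-dimethyl-9-[2-methyl-4-(triisopropylsilyloxy)-6-vinylphenoxy]undeca-1,5,10-trien-3-yl acrylate F8. Double ring-closing metathesis (Grubbs II) now forms only disubstituted ring alkenes and gives (R)-5-{(E)-5-[(S)-2,8-dimethyl-6-(triisopropylsilyloxy)-2H-chromen-2-yl]-2-methylpent-2-en-1-yl}furan-2(5H)-one F9. α-Iodination with I2 and pyridine in CH2Cl2 (addition–elimination through the pyridinium enolate, which does not touch C5) gives the corresponding 3-iodofuran-2(5H)-one F10. Negishi coupling of F10 with (4-methylpent-3-en-1-yl)zinc bromide F11, made from 15 with zinc dust and LiCl, under Pd(0) in THF at rt gives 21.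

3. Step 7. Hydroboration of the conjugated diene may lose regiocontrol, and the two free hydroxyls may interfere with the borane (B–O formation, protodeboronation of the alkylborane before coupling). The fallback assembles the chain by the iterative alkyne sequence instead. It sets out from 10 and comes back at 12. [4-(Trimethylsilyl)but-3-yn-1-yl]zinc iodide F12, made from bought 4-iodo-1-(trimethylsilyl)but-1-yne and zinc, is coupled with 10 under Pd(dppf)Cl2 (an extra equivalent of the zinc reagent is taken up by the hydroxyl) to give (R,E)-5-methyl-10-(trimethylsilyl)deca-1,5-dien-9-yn-3-ol F13. K2CO3 in MeOH removes the silyl group to give (R,E)-5-methyldeca-1,5-dien-9-yn-3-ol F14. Zr-catalysed methylalumination of the terminal alkyne (AlMe3, Cp2ZrCl2), conversion into the alanate with n-BuLi and reaction with paraformaldehyde give the E allylic alcohol 12.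

**Further compounds**

F1 | step 9 | (Z)-3-iodobut-2-en-1-ol | C/C(I)=C/CO
F2 | step 9 | (Z)-5-[2-hydroxy-3-methyl-5-(triisopropylsilyloxy)phenyl]-3-methylpent-2-en-1-ol | C/C(CCc1cc(O[Si](C(C)C)(C(C)C)C(C)C)cc(C)c1O)=C/CO
F3 | step 9 | (Z)-5-[2-hydroxy-3-methyl-5-(triisopropylsilyloxy)phenyl]-3-methylpent-2-en-1-yl methyl carbonate | C/C(CCc1cc(O[Si](C(C)C)(C(C)C)C(C)C)cc(C)c1O)=C/COC(=O)OC
F4 | step 9 | (R)-2,8-dimethyl-6-(triisopropylsilyloxy)-2-vinylchroman | C=C[C@@]1(C)CCc2cc(O[Si](C(C)C)(C(C)C)C(C)C)cc(C)c2O1
F5 | step 9 | (S)-2,8-dimethyl-6-(triisopropylsilyloxy)-2-vinyl-2H-chromene | C=C[C@@]1(C)C=Cc2cc(O[Si](C(C)C)(C(C)C)C(C)C)cc(C)c2O1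
F6 | step 9 | (3R,5E)-8-[(S)-2,8-dimethyl-6-(triisopropylsilyloxy)-2H-chromen-2-yl]-5-methylocta-1,5-dien-3-ol | C=C[C@@H](C/C(C)=C/CC[C@@]1(C)C=Cc2cc(O[Si](C(C)C)(C(C)C)C(C)C)cc(C)c2O1)O
F7 | step 9 | (3R,5E)-8-[(S)-2,8-dimethyl-6-(triisopropylsilyloxy)-2H-chromen-2-yl]-5-methylocta-1,5-dien-3-yl 6-methyl-2-methylenehept-5-enoate | C=C[C@@H](C/C(C)=C/CC[C@@]1(C)C=Cc2cc(O[Si](C(C)C)(C(C)C)C(C)C)cc(C)c2O1)OC(=O)C(=C)CCC=C(C)C
F8 | step 14 | (3R,5E,9S)-5,9-dimethyl-9-[2-methyl-4-(triisopropylsilyloxy)-6-vinylphenoxy]undeca-1,5,10-trien-3-yl acrylate | C=C[C@@H](C/C(C)=C/CC[C@@](C)(C=C)Oc1c(C)cc(O[Si](C(C)C)(C(C)C)C(C)C)cc1C=C)OC(=O)C=C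
F9 | step 14 | (R)-5-{(E)-5-[(S)-2,8-dimethyl-6-(triisopropylsilyloxy)-2H-chromen-2-yl]-2-methylpent-2-en-1-yl}furan-2(5H)-one | O=C1C=C[C@@H](C/C(C)=C/CC[C@@]2(C)C=Cc3cc(O[Si](C(C)C)(C(C)C)C(C)C)cc(C)c3O2)O1
F10 | step 14 | (R)-5-{(E)-5-[(S)-2,8-dimethyl-6-(triisopropylsilyloxy)-2H-chromen-2-yl]-2-methylpent-2-en-1-yl}-3-iodofuran-2(5H)-one | O=C1C(I)=C[C@@H](C/C(C)=C/CC[C@@]2(C)C=Cc3cc(O[Si](C(C)C)(C(C)C)C(C)C)cc(C)c3O2)O1
F11 | step 14 | (4-methylpent-3-en-1-yl)zinc bromide | CC(C)=CCC[Zn]Br
F12 | step 7 | [4-(trimethylsilyl)but-3-yn-1-yl]zinc iodide | C[Si](C)(C)C#CCC[Zn]I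
F13 | step 7 | (R,E)-5-methyl-10-(trimethylsilyl)deca-1,5-dien-9-yn-3-ol | C=C[C@@H](C/C(C)=C/CCC#C[Si](C)(C)C)O
F14 | step 7 | (R,E)-5-methyldeca-1,5-dien-9-yn-3-ol | C=C[C@@H](C/C(C)=C/CCC#C)O
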